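The route rests on cutting the bond between the alkyne and ring carbon C1 of the cyclohexene, the alkenyl carbon flanked by the gem-dimethyl carbon C6 and the methyl-bearing C2. A Sonogashira coupling of an unprotected hydroxy enol triflate with a C21 polyenynal forms this bond and should deliver the target in the last step. It exploits two features: ring C1 is a masked ketone carbon that can enolize only toward C2, so the triflate forms as one regioisomer while the methyl stereocenter of actinol is erased; and the chain beyond the alkyne is all-E crocetindial, so the alkyne partner arises by one-carbon homologation of that symmetric C20 dialdehyde.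

Key step: step 4

Assumption: (4R,6R)-actinol (1) and all-E crocetindial (5) are taken as purchasable; the single stereocenter of the target (the R carbinol carbon) is C4 of actinol and is touched by no step, and all seven E double bonds are those of crocetindial.

Step 1
Reactants: 1 (4R,6R)-4-hydroxy-2,2,6-trimethylcyclohexan-1-one (actinol)
Product: 2 (4R,6R)-2,2,6-trimethyl-4-(triethylsilyloxy)cyclohexan-1-one
Conditions: TESCl, imidazole, DMF, 0 °C → rt
Reagents that add atoms: chlorotriethylsilane (TESCl), CC[Si](Cl)(CC)CC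
Why: Imidazole-promoted silyl ether formation at the unhindered secondary alcohol should leave the ketone and both stereocenters untouched and blocks alkoxide formation and O-sulfonylation in step 2.

Step 2
Reactants: 2 (4R,6R)-2,2,6-trimethyl-4-(triethylsilyloxy)cyclohexan-1-one
Product: 4 (4R)-4-hydroxy-2,6,6-trimethylcyclohex-1-en-1-yl trifluoromethanesulfonate, via TES-protected enol triflate 3 (not isolated)
Conditions: LiN(i-Pr)2, THF, −78 → 0 °C; PhNTf2, 0 °C → rt; then 1 M aq HCl, THF, rt
Reagents that add atoms: N-phenylbis(trifluoromethanesulfonimide) (PhNTf2), O=S(=O)(N(c1ccccc1)S(=O)(=O)C(F)(F)F)C(F)(F)F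
Why: Enol triflate formation by enolate O-sulfonylation should give a single regioisomer because only C6 carries an α-hydrogen (C2 is quaternary), which also erases the C6 methyl stereocenter, and dilute acid then cleaves the labile triethylsilyl ether while the enol triflate and the R carbinol remain intact.

Step 3
Reactants: 5 all-E crocetindial, (2E,4E,6E,8E,10E,12E,14E)-2,6,11,15-tetramethylhexadeca-2,4,6,8,10,12,14-heptaenedial
Product: 6 (2E,4E,6E,8E,10E,12E,14E)-2,6,11,15-tetramethylheptadeca-2,4,6,8,10,12,14-heptaen-16-ynal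
Conditions: TMSCHN2 (0.8 equiv), n-BuLi (0.8 equiv), THF, −78 °C; added slowly to 5 in THF, −78 °C → rt; then H2O; dark, argon; unreacted 5 recovered
Reagents that add atoms: trimethylsilyldiazomethane (TMSCHN2), C[Si](C)(C)C=[N+]=[N-]
Why: In this Colvin rearrangement (Seyferth–Gilbert-type homologation) the lithiated diazomethane adds to one aldehyde, Peterson-type loss of Me3SiOLi and then N2 gives an alkylidene carbene, and its 1,2-hydrogen shift should give the terminal enyne without touching the E double bonds; sub-stoichiometric reagent added to the dialdehyde holds the reaction at the mono stage, and the methanol-free conditions avoid conjugate addition to the enal.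

Step 4
Reactants: 4 (4R)-4-hydroxy-2,6,6-trimethylcyclohex-1-en-1-yl trifluoromethanesulfonate (1.5 equiv) and 6 (2E,4E,6E,8E,10E,12E,14E)-2,6,11,15-tetramethylheptadeca-2,4,6,8,10,12,14-heptaen-16-ynal
Product: 7 (2E,4E,6E,8E,10E,12E,14E)-17-[(4R)-4-hydroxy-2,6,6-trimethylcyclohex-1-en-1-yl]-2,6,11,15-tetramethylheptadeca-2,4,6,8,10,12,14-heptaen-16-ynal, the target
Conditions: Pd(PPh3)4 (10 mol %), CuI (20 mol %), Et3N, DMF, degassed, dark, 45 °C
Reagents that add atoms: none
Why: Zerovalent palladium inserts into the C–O bond of the enol triflate 4, the copper acetylide formed from 6, CuI and Et3N transfers its alkynyl group to palladium, and reductive elimination forms the C(sp2)–C(sp) bond between ring carbon C1 and the alkyne. The closest known reaction type is the Sonogashira coupling of hindered 2,6,6-trimethylcyclohexenyl triflates with terminal enynes, the usual entry to 7,8-didehydro carotenoid end groups. No ring is closed and no stereocenter is created; the R carbinol is remote and should pass through unchanged. The step needs cross-coupling to win over oxidative alkyne dimerization and needs the seven E double bonds and the aldehyde to survive, which is secured by rigorous degassing, darkness, mild temperature, an excess of 4 and a tertiary amine base that cannot condense with the aldehyde. The position of the ring double bond is already defined by the enol triflate made in step 2, and because the Pd(PPh3)4/CuI system tolerates the free hydroxyl and the aldehyde, no protecting group has to be removed from the sensitive polyene afterwards.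

Compound list
1 | (4R,6R)-4-hydroxy-2,2,6-trimethylcyclohexan-1-one (actinol) | C[C@H]1C(=O)C(C)(C)C[C@H](O)C1 | starting material
2 | (4R,6R)-2,2,6-trimethyl-4-(triethylsilyloxy)cyclohexan-1-one | C[C@H]1C(=O)C(C)(C)C[C@H](O[Si](CC)(CC)CC)C1 | intermediate
3 | (4R)-2,6,6-trimethyl-4-(triethylsilyloxy)cyclohex-1-en-1-yl trifluoromethanesulfonate (formed and desilylated within step 2) | CC1=C(OS(=O)(=O)C(F)(F)F)C(C)(C)C[C@H](O[Si](CC)(CC)CC)C1 | intermediate
4 | (4R)-4-hydroxy-2,6,6-trimethylcyclohex-1-en-1-yl trifluoromethanesulfonate | CC1=C(OS(=O)(=O)C(F)(F)F)C(C)(C)C[C@H](O)C1 | intermediate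
5 | all-E crocetindial, (2E,4E,6E,8E,10E,12E,14E)-2,6,11,15-tetramethylhexadeca-2,4,6,8,10,12,14-heptaenedial | O=C/C(C)=C/C=C/C(C)=C/C=C/C=C(C)/C=C/C=C(\C)C=O | starting material
6 | (2E,4E,6E,8E,10E,12E,14E)-2,6,11,15-tetramethylheptadeca-2,4,6,8,10,12,14-heptaen-16-ynal | C#C/C(C)=C/C=C/C(C)=C/C=C/C=C(C)/C=C/C=C(\C)C=O | intermediate
7 | (2E,4E,6E,8E,10E,12E,14E)-17-[(4R)-4-hydroxy-2,6,6-trimethylcyclohex-1-en-1-yl]-2,6,11,15-tetramethylheptadeca-2,4,6,8,10,12,14-heptaen-16-ynal | CC1=C(C#C/C(C)=C/C=C/C(C)=C/C=C/C=C(C)/C=C/C=C(\C)C=O)C(C)(C)C[C@H](O)C1 | target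

Total step count: 4. Longest linear sequence: 3 steps (1 → 2 → 4 → 7); the other branch is 2 steps (5 → 6 → 7).

Steps most likely to fail

Step 4. Oxidative addition into the hindered, electron-rich tetrasubstituted enol triflate may be slow, so that oxidative dimerization of the alkyne, E/Z isomerization next to the alkyne or decay of the polyenal could overtake the coupling. The fallback sets out from 6 and 2 and comes back to the route at 7; it makes the same bond by carbonyl addition and dehydration instead of cross-coupling. Aldehyde 6 would be masked (HC(OMe)3, PPTS, MeOH) as (3E,5E,7E,9E,11E,13E,15E)-17,17-dimethoxy-3,7,12,16-tetramethylheptadeca-3,5,7,9,11,13,15-heptaen-1-yne F1. Its lithium acetylide (n-BuLi, THF, −78 °C) would be added to ketone 2 to give the tertiary propargylic alcohol (4R,6R)-1-[(3E,5E,7E,9E,11E,13E,15E)-17,17-dimethoxy-3,7,12,16-tetramethylheptadeca-3,5,7,9,11,13,15-heptaen-1-yn-1-yl]-2,2,6-trimethyl-4-(triethylsilyloxy)cyclohexan-1-ol F2, either epimer at the new carbinol carbon being usable. Dehydration (POCl3, pyridine, 50 °C) can only run toward the methyl-bearing ring carbon, since the other neighbour is quaternary, and should give the protected enyne triethyl{[(1R)-4-[(3E,5E,7E,9E,11E,13E,15E)-17,17-dimethoxy-3,7,12,16-tetramethylheptadeca-3,5,7,9,11,13,15-heptaen-1-yn-1-yl]-3,5,5-trimethylcyclohex-3-en-1-yl]oxy}silane F3. PPTS in wet acetone would then remove the acetal and the silyl ether together to give 7.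

Step 3. The diazo anion may react at both aldehyde termini, may add to the polyenal by dipolar cycloaddition or conjugate addition, or may meet poorly dissolved dialdehyde at low temperature. The fallback sets out from 5 and comes back to the route at 6; it is a protected Corey–Fuchs sequence. Ramirez olefination of 5 with one equivalent of CBr4 and PPh3 (CH2Cl2, 0 °C, in which 5 dissolves) should give (2E,4E,6E,8E,10E,12E,14E)-17,17-dibromo-2,6,11,15-tetramethylheptadeca-2,4,6,8,10,12,14,16-octaenal F4. The remaining aldehyde would be masked with 2,2-dimethylpropane-1,3-diol (PPTS, MgSO4, CH2Cl2) as 2-[(1E,3E,5E,7E,9E,11E,13E)-16,16-dibromo-1,5,10,14-tetramethylhexadeca-1,3,5,7,9,11,13,15-octaen-1-yl]-5,5-dimethyl-1,3-dioxane F5. Treatment with n-BuLi (2.1 equiv, THF, −78 °C, then H2O) should give 2-[(1E,3E,5E,7E,9E,11E,13E)-1,5,10,14-tetramethylhexadeca-1,3,5,7,9,11,13-heptaen-15-yn-1-yl]-5,5-dimethyl-1,3-dioxane F6, and PPTS in wet acetone would release 6.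

Step 2. Deprotonation at the hindered tertiary α-carbon may be incomplete, and the slow sulfonylation of the tetrasubstituted enolate may let amide attack on PhNTf2 or early silyl loss compete. The fallback sets out from 1 and comes back to the route at 7; it replaces the triflate by a vinyl iodide made by the Barton hydrazone iodination, without any protecting group. Ketone 1 would be condensed with hydrazine hydrate (Et3N, EtOH, reflux) to the hydrazone of (4R,6R)-4-hydroxy-2,2,6-trimethylcyclohexan-1-one F7. Iodine and 1,1,3,3-tetramethylguanidine (THF, 0 °C → rt, then brief warming) should convert it into (1R)-4-iodo-3,5,5-trimethylcyclohex-3-en-1-ol F8, again as a single alkene regioisomer because only one α-carbon bears hydrogen. F8 would take the place of 4 in step 4, where the faster oxidative addition of the iodide should allow room temperature, and gives 7.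

Further compounds
F1 | step 4 | (3E,5E,7E,9E,11E,13E,15E)-17,17-dimethoxy-3,7,12,16-tetramethylheptadeca-3,5,7,9,11,13,15-heptaen-1-yne | C#C/C(C)=C/C=C/C(C)=C/C=C/C=C(C)/C=C/C=C(\C)C(OC)OC
F2 | step 4 | (4R,6R)-1-[(3E,5E,7E,9E,11E,13E,15E)-17,17-dimethoxy-3,7,12,16-tetramethylheptadeca-3,5,7,9,11,13,15-heptaen-1-yn-1-yl]-2,2,6-trimethyl-4-(triethylsilyloxy)cyclohexan-1-ol (either C1 epimer) | C[C@H]1C(O)(C#C/C(C)=C/C=C/C(C)=C/C=C/C=C(C)/C=C/C=C(\C)C(OC)OC)C(C)(C)C[C@H](O[Si](CC)(CC)CC)C1
F3 | step 4 | triethyl{[(1R)-4-[(3E,5E,7E,9E,11E,13E,15E)-17,17-dimethoxy-3,7,12,16-tetramethylheptadeca-3,5,7,9,11,13,15-heptaen-1-yn-1-yl]-3,5,5-trimethylcyclohex-3-en-1-yl]oxy}silane | CC1=C(C#C/C(C)=C/C=C/C(C)=C/C=C/C=C(C)/C=C/C=C(\C)C(OC)OC)C(C)(C)C[C@H](O[Si](CC)(CC)CC)C1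
F4 | step 3 | (2E,4E,6E,8E,10E,12E,14E)-17,17-dibromo-2,6,11,15-tetramethylheptadeca-2,4,6,8,10,12,14,16-octaenal | BrC(Br)=C/C(C)=C/C=C/C(C)=C/C=C/C=C(C)/C=C/C=C(\C)C=O
F5 | step 3 | 2-[(1E,3E,5E,7E,9E,11E,13E)-16,16-dibromo-1,5,10,14-tetramethylhexadeca-1,3,5,7,9,11,13,15-octaen-1-yl]-5,5-dimethyl-1,3-dioxane | BrC(Br)=C/C(C)=C/C=C/C(C)=C/C=C/C=C(C)/C=C/C=C(\C)C1OCC(C)(C)CO1
F6 | step 3 | 2-[(1E,3E,5E,7E,9E,11E,13E)-1,5,10,14-tetramethylhexadeca-1,3,5,7,9,11,13-heptaen-15-yn-1-yl]-5,5-dimethyl-1,3-dioxane | C#C/C(C)=C/C=C/C(C)=C/C=C/C=C(C)/C=C/C=C(\C)C1OCC(C)(C)CO1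
F7 | step 2 | hydrazone of (4R,6R)-4-hydroxy-2,2,6-trimethylcyclohexan-1-one | C[C@H]1C(=NN)C(C)(C)C[C@H](O)C1
F8 | step 2 | (1R)-4-iodo-3,5,5-trimethylcyclohex-3-en-1-ol | CC1=C(I)C(C)(C)C[C@H](O)C1
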